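The cyclohexane is disconnected at the bond between the alkylidene ring carbon C1 (β-carbon of the exocyclic enal) and the neighbouring ring methylene C6, which lies β to the oxygen-bearing ring carbon C4. These two carbons are the β-positions of a latent 1,6-dicarbonyl array (C4 ketone, enal as ester), so they are joined reductively: a nickel-catalysed cyclisation of an (E)-enol tosylate onto a vinyl ketone closes the ring and transfers the tetrasubstituted alkene geometry in one operation. The acyclic precursor carries C2 and the quaternary C3 from an enantioselective Ireland–Claisen rearrangement of a geranyl ester; C4 is set afterwards by ring-controlled methyl addition, and the triene by cross-metathesis and olefination.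

Key step: step 8

Assumption: the (4S,5S)-diazaborolidine controller with i-Pr2NEt in CH2Cl2 is taken to give the Z(O)-boron ketene acetal and the (2S,3R)-acid; if the facial sense is the opposite, the (4R,5R)-controller is used and nothing else changes.

Ring locants used below: C1 alkylidene carbon, C2 CH bearing the three-carbon chain, C3 quaternary carbon, C4 oxygen-bearing carbon, C5 and C6 methylenes.

Step 1
Reactants: 1 geraniol; 2 5-bromopentanoyl chloride
Product: 3 (2E)-3,7-dimethylocta-2,6-dien-1-yl 5-bromopentanoate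
Conditions: pyridine, CH2Cl2, 0 °C to rt
Reagents that add atoms: none
Why: Acylation of the primary allylic alcohol by the acid chloride (esterification) with pyridine as HCl scavenger; no stereocentre is formed.

Step 2
Reactants: 3
Product: 4 (2E)-3,7-dimethylocta-2,6-dien-1-yl 5-(pivaloyloxy)pentanoate
Conditions: CsO2CCMe3, DMF, 50 °C
Reagents that add atoms: cesium pivalate, CC(C)(C)C(=O)[O-].[Cs+]
Why: SN2 displacement of the primary bromide by the carboxylate installs a non-enolisable, base-stable pivalate that masks the future hydroxypropyl oxygen.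

Step 3
Reactants: 4
Product: 7 (2S,3R)-3-ethenyl-3,7-dimethyl-2-[3-(pivaloyloxy)propyl]oct-6-enoic acid, via Z(O)-boron ketene acetal 5 (not isolated), via acyloxyborane 6 (not isolated)
Conditions: (4S,5S)-2-bromo-1,3-bis{[3,5-bis(trifluoromethyl)phenyl]sulfonyl}-4,5-diphenyl-1,3,2-diazaborolidine (1.1 equiv), i-Pr2NEt, CH2Cl2, −78 °C, then −20 °C to rt; aqueous work-up
Reagents that add atoms: none
Why: Enantioselective boron-mediated Ireland–Claisen rearrangement: in the chair transition state the pivaloyloxypropyl chain of the Z(O)-ketene acetal and the homoprenyl group of the (E)-allyl unit are pseudo-equatorial and the methyl pseudo-axial, which fixes the relative configuration of the quaternary carbon (future C3) and its neighbour (future C2), while the chiral boron controller selects the enolate face and so the (2S,3R) absolute configuration.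

Step 4
Reactants: 7
Product: 9 methyl (4S,5R)-5-ethenyl-2,5,9-trimethyl-3-oxo-4-[3-(pivaloyloxy)propyl]dec-8-enoate as a mixture at C2 of the chain, via acyl imidazolide 8 (not isolated)
Conditions: 1,1′-carbonyldiimidazole, THF, rt; then pre-formed enolate from methyl propanoate and LiN(i-Pr)2 (3 equiv), THF, −78 °C; aq. NH4Cl
Reagents that add atoms: methyl propanoate, CCC(=O)OC
Why: Crossed Claisen condensation of the acyl imidazolide with the ester enolate; the product is held as its stabilised enolate, so the stereocentre next to the new ketone is not enolised, and the new CH(CH3) centre is erased in step 5.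

Step 5
Reactants: 9
Product: 10 methyl (2E,4S,5R)-5-ethenyl-2,5,9-trimethyl-4-[3-(pivaloyloxy)propyl]-3-(tosyloxy)deca-2,8-dienoate
Conditions: TsCl, N-methylimidazole, Et3N, toluene, 0 °C
Reagents that add atoms: p-toluenesulfonyl chloride, Cc1ccc(cc1)S(=O)(=O)Cl
Why: Stereoselective O-sulfonylation of an α-substituted β-keto ester under lithium-free, non-chelating amine conditions, which should favour the (E)-enol tosylate (OTs trans to CO2Me, cis to CH3) and so fix the future exocyclic alkene geometry.

Step 6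
Reactants: 10
Product: 11 methyl (2E,4S,5S)-5-acetyl-2,5,9-trimethyl-4-[3-(pivaloyloxy)propyl]-3-(tosyloxy)deca-2,8-dienoate
Conditions: PdCl2 (10 mol%), CuCl, O2 (1 atm), DMF–H2O, rt
Reagents that add atoms: water, O
Why: Tsuji–Wacker oxidation is Markovnikov and selective for the monosubstituted vinyl group over the trisubstituted and tetrasubstituted alkenes, giving the methyl ketone at the future C4.

Step 7
Reactants: 11
Product: 12 methyl (2E,4S,5S)-2,5,9-trimethyl-4-[3-(pivaloyloxy)propyl]-5-(prop-2-enoyl)-3-(tosyloxy)deca-2,8-dienoate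
Conditions: (CH2O)n, i-Pr2NH·CF3CO2H, CF3CO2H (cat.), THF, reflux
Reagents that add atoms: formaldehyde (as paraformaldehyde), C=O
Why: Amine-salt-promoted Mannich-type α-methylenation (aldol condensation with formaldehyde) of a methyl ketone that can enolise on one side only, giving the vinyl ketone whose terminal CH2 is the future C6.

Step 8
Reactants: 12
Product: 14 methyl (2Z)-2-[(2R,3S)-3-methyl-3-(4-methylpent-3-en-1-yl)-4-oxo-2-[3-(pivaloyloxy)propyl]cyclohexylidene]propanoate, via triethylsilyl enol ether 13 (not isolated)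
Conditions: NiBr2(dme) (10 mol%), neocuproine (12 mol%), Mn powder (3 equiv), Et3SiCl (1.5 equiv), DMF, 0.01 M, rt to 40 °C; then 1 M HCl, THF
Reagents that add atoms: none
Why: Proposed new method: Mn reduces the divalent nickel precatalyst to zerovalent nickel, which adds with Et3SiCl to the vinyl ketone to give a 1-(triethylsilyloxy)allylnickel whose only unsubstituted terminus is C6; the tethered alkenyl C1–OTs bond then adds oxidatively to the reduced nickel centre and reductive elimination joins C1 to C6, releasing silyl enol ether 13, which is hydrolysed on work-up. The closest known reaction type is the intermolecular nickel-catalysed reductive conjugate addition of aryl and alkenyl halides to enones with a chlorosilane and Mn, together with nickel-mediated intramolecular alkenyl halide–enone cyclisations. The six-membered ring closes in the 6-endo-trig mode with respect to the enone. No stereocentre is formed; the exocyclic alkene geometry (CH3 cis to C6, CO2Me cis to C2) is inherited from the (E)-enol tosylate by retention in oxidative addition and reductive elimination. The step needs bond formation at C6 and not C5, retention of alkene geometry, and cyclisation in preference to dimerisation: the silyloxyallyl unit can couple only at its free terminus C6, the non-chelated alkenylnickel is trapped quickly by the tethered partner, and high dilution favours ring closure.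

Step 9
Reactants: 14
Product: 15 methyl (2Z)-2-[(2R,3S,4S)-4-hydroxy-3,4-dimethyl-3-(4-methylpent-3-en-1-yl)-2-[3-(pivaloyloxy)propyl]cyclohexylidene]propanoate
Conditions: MeMgBr, CeCl3 (anhydrous), THF, −78 °C
Reagents that add atoms: methylmagnesium bromide, C[Mg]Br
Why: Ketone-selective 1,2-addition of the weakly basic organocerium: the ester cis to C2 forces the C2 chain axial by A(1,3) strain, that chain blocks the axial trajectory at C4 through a 1,3-diaxial contact, so methyl should enter equatorially and leave the hydroxyl axial and cis to the C2 chain (4S).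

Step 10
Reactants: 15
Product: 16 methyl (2Z)-2-[(2R,3S,4S)-4-hydroxy-3,4-dimethyl-3-[(3E)-4-methyl-5-oxopent-3-en-1-yl]-2-[3-(pivaloyloxy)propyl]cyclohexylidene]propanoate
Conditions: methacrolein (excess), second-generation Hoveyda–Grubbs catalyst (10 mol%), CH2Cl2, 40 °C
Reagents that add atoms: methacrolein, CC(=C)C=O
Why: Olefin cross-metathesis of the prenyl-type alkene with methacrolein releases isobutene and should give the thermodynamically preferred (E)-2-methyl enal, the tetrasubstituted enoate being inert.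

Step 11
Reactants: 17 geranyl bromide
Product: 18 diethyl [(2E)-3,7-dimethylocta-2,6-dien-1-yl]phosphonate
Conditions: P(OEt)3, neat, 130 °C
Reagents that add atoms: triethyl phosphite, CCOP(OCC)OCC
Why: Michaelis–Arbuzov reaction at the primary allylic carbon keeps the (E)-geometry of the geranyl unit.

Step 12
Reactants: 16; 18
Product: 19 methyl (2Z)-2-[(2R,3S,4S)-4-hydroxy-3,4-dimethyl-2-[3-(pivaloyloxy)propyl]-3-[(3E,5E,7E)-4,8,12-trimethyltrideca-3,5,7,11-tetraen-1-yl]cyclohexylidene]propanoate
Conditions: 18 (2.5 equiv), n-BuLi, THF, −78 °C; then 16, −78 °C to rt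
Reagents that add atoms: none
Why: Horner–Wadsworth–Emmons olefination of the unhindered side-chain enal by the lithiated allylic phosphonate at its α-carbon should give the new disubstituted double bond E and complete the (E,E,E)-triene, the excess anion covering the free tertiary hydroxyl.

Step 13
Reactants: 19
Product: 20 (2Z)-2-[(2R,3S,4S)-4-hydroxy-2-(3-hydroxypropyl)-3,4-dimethyl-3-[(3E,5E,7E)-4,8,12-trimethyltrideca-3,5,7,11-tetraen-1-yl]cyclohexylidene]propan-1-ol
Conditions: i-Bu2AlH (excess), CH2Cl2, −78 to 0 °C; aq. potassium sodium tartrate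
Reagents that add atoms: none
Why: Hydride reduction converts the conjugated methyl ester into the allylic alcohol (1,2-reduction) and cleaves the pivalate in the same operation, without touching the triene or the stereocentres.

Step 14
Reactants: 20
Product: 21 (2Z)-2-[(2R,3S,4S)-4-hydroxy-2-(3-hydroxypropyl)-3,4-dimethyl-3-[(3E,5E,7E)-4,8,12-trimethyltrideca-3,5,7,11-tetraen-1-yl]cyclohexylidene]propanal (CNP0237252.1)
Conditions: MnO2 (activated, excess), CH2Cl2, rt
Reagents that add atoms: none
Why: Chemoselective MnO2 oxidation of the allylic primary alcohol gives the (Z)-enal and leaves the saturated primary and the tertiary alcohols untouched.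

Compound list

1 | geraniol, (2E)-3,7-dimethylocta-2,6-dien-1-ol | CC(C)=CCC/C(C)=C/CO | starting material
2 | 5-bromopentanoyl chloride | O=C(Cl)CCCCBr | starting material
3 | (2E)-3,7-dimethylocta-2,6-dien-1-yl 5-bromopentanoate | CC(C)=CCC/C(C)=C/COC(=O)CCCCBr | intermediate
4 | (2E)-3,7-dimethylocta-2,6-dien-1-yl 5-(pivaloyloxy)pentanoate | CC(C)=CCC/C(C)=C/COC(=O)CCCCOC(=O)C(C)(C)C | intermediate
5 | Z(O)-boron ketene acetal of 4 (enolate oxygen bound to the (4S,5S)-diazaborolidine boron, pivaloyloxypropyl chain cis to O–B) | CC(C)=CCC/C(C)=C/CO/C(OB1N(S(=O)(=O)c2cc(cc(c2)C(F)(F)F)C(F)(F)F)[C@@H](c2ccccc2)[C@H](c2ccccc2)N1S(=O)(=O)c2cc(cc(c2)C(F)(F)F)C(F)(F)F)=C/CCCOC(=O)C(C)(C)C | intermediate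
6 | acyloxyborane of acid 7 (carboxyl oxygen bound to the same diazaborolidine boron) | CC(C)=CCC[C@@](C=C)(C)[C@H](CCCOC(=O)C(C)(C)C)C(=O)OB1N(S(=O)(=O)c2cc(cc(c2)C(F)(F)F)C(F)(F)F)[C@@H](c2ccccc2)[C@H](c2ccccc2)N1S(=O)(=O)c2cc(cc(c2)C(F)(F)F)C(F)(F)F | intermediate
7 | (2S,3R)-3-ethenyl-3,7-dimethyl-2-[3-(pivaloyloxy)propyl]oct-6-enoic acid | CC(C)=CCC[C@@](C=C)(C)[C@H](CCCOC(=O)C(C)(C)C)C(=O)O | intermediate
8 | N-acylimidazole (acyl imidazolide) of acid 7 | CC(C)=CCC[C@@](C=C)(C)[C@H](CCCOC(=O)C(C)(C)C)C(=O)n1ccnc1 | intermediate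
9 | methyl (4S,5R)-5-ethenyl-2,5,9-trimethyl-3-oxo-4-[3-(pivaloyloxy)propyl]dec-8-enoate (mixture at C2) | CC(C)=CCC[C@@](C=C)(C)[C@H](CCCOC(=O)C(C)(C)C)C(=O)C(C)C(=O)OC | intermediate
10 | methyl (2E,4S,5R)-5-ethenyl-2,5,9-trimethyl-4-[3-(pivaloyloxy)propyl]-3-(tosyloxy)deca-2,8-dienoate | CC(C)=CCC[C@@](C=C)(C)[C@H](CCCOC(=O)C(C)(C)C)/C(=C(/C)C(=O)OC)OS(=O)(=O)c1ccc(C)cc1 | intermediate
11 | methyl (2E,4S,5S)-5-acetyl-2,5,9-trimethyl-4-[3-(pivaloyloxy)propyl]-3-(tosyloxy)deca-2,8-dienoate | CC(C)=CCC[C@@](C(C)=O)(C)[C@H](CCCOC(=O)C(C)(C)C)/C(=C(/C)C(=O)OC)OS(=O)(=O)c1ccc(C)cc1 | intermediate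
12 | methyl (2E,4S,5S)-2,5,9-trimethyl-4-[3-(pivaloyloxy)propyl]-5-(prop-2-enoyl)-3-(tosyloxy)deca-2,8-dienoate | CC(C)=CCC[C@@](C(=O)C=C)(C)[C@H](CCCOC(=O)C(C)(C)C)/C(=C(/C)C(=O)OC)OS(=O)(=O)c1ccc(C)cc1 | intermediate
13 | methyl (2Z)-2-[(2R,3S)-3-methyl-3-(4-methylpent-3-en-1-yl)-2-[3-(pivaloyloxy)propyl]-4-(triethylsilyloxy)cyclohex-4-en-1-ylidene]propanoate | CC(C)=CCC[C@@]1(C)[C@H](CCCOC(=O)C(C)(C)C)/C(=C(/C)C(=O)OC)CC=C1O[Si](CC)(CC)CC | intermediate
14 | methyl (2Z)-2-[(2R,3S)-3-methyl-3-(4-methylpent-3-en-1-yl)-4-oxo-2-[3-(pivaloyloxy)propyl]cyclohexylidene]propanoate | CC(C)=CCC[C@@]1(C)[C@H](CCCOC(=O)C(C)(C)C)/C(=C(/C)C(=O)OC)CCC1=O | intermediate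
15 | methyl (2Z)-2-[(2R,3S,4S)-4-hydroxy-3,4-dimethyl-3-(4-methylpent-3-en-1-yl)-2-[3-(pivaloyloxy)propyl]cyclohexylidene]propanoate | CC(C)=CCC[C@@]1(C)[C@H](CCCOC(=O)C(C)(C)C)/C(=C(/C)C(=O)OC)CC[C@]1(C)O | intermediate
16 | methyl (2Z)-2-[(2R,3S,4S)-4-hydroxy-3,4-dimethyl-3-[(3E)-4-methyl-5-oxopent-3-en-1-yl]-2-[3-(pivaloyloxy)propyl]cyclohexylidene]propanoate | O=C/C(C)=C/CC[C@@]1(C)[C@H](CCCOC(=O)C(C)(C)C)/C(=C(/C)C(=O)OC)CC[C@]1(C)O | intermediate
17 | geranyl bromide, (2E)-1-bromo-3,7-dimethylocta-2,6-diene | CC(C)=CCC/C(C)=C/CBr | starting material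
18 | diethyl [(2E)-3,7-dimethylocta-2,6-dien-1-yl]phosphonate | CC(C)=CCC/C(C)=C/CP(=O)(OCC)OCC | intermediate
19 | methyl (2Z)-2-[(2R,3S,4S)-4-hydroxy-3,4-dimethyl-2-[3-(pivaloyloxy)propyl]-3-[(3E,5E,7E)-4,8,12-trimethyltrideca-3,5,7,11-tetraen-1-yl]cyclohexylidene]propanoate | CC(C)=CCC/C(C)=C/C=C/C(C)=C/CC[C@@]1(C)[C@H](CCCOC(=O)C(C)(C)C)/C(=C(/C)C(=O)OC)CC[C@]1(C)O | intermediate
20 | (2Z)-2-[(2R,3S,4S)-4-hydroxy-2-(3-hydroxypropyl)-3,4-dimethyl-3-[(3E,5E,7E)-4,8,12-trimethyltrideca-3,5,7,11-tetraen-1-yl]cyclohexylidene]propan-1-ol | CC(C)=CCC/C(C)=C/C=C/C(C)=C/CC[C@@]1(C)[C@H](CCCO)/C(=C(/C)CO)CC[C@]1(C)O | intermediate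
21 | (2Z)-2-[(2R,3S,4S)-4-hydroxy-2-(3-hydroxypropyl)-3,4-dimethyl-3-[(3E,5E,7E)-4,8,12-trimethyltrideca-3,5,7,11-tetraen-1-yl]cyclohexylidene]propanal | CC(C)=CCC/C(C)=C/C=C/C(C)=C/CC[C@@]1(C)[C@H](CCCO)/C(=C(/C)C=O)CC[C@]1(C)O | target

Total step count: 14. Longest linear sequence: 13 steps (steps 1 to 10 and 12 to 14; step 11 prepares the phosphonate).

Steps most likely to fail

Step 8 (proposed new method). The alkenylnickel may undergo hydrodetosylation or homocoupling, the enone may dimerise reductively, oxidative addition into the C–OTs bond may be slow, or the alkenylnickel may lose its geometry before C–C bond formation. The fallback uses known chemistry, sets out from 12 and comes back at 14. Copper-catalysed conjugate borylation of the vinyl ketone (CuCl, Xantphos, NaOt-Bu, B2pin2, MeOH, THF, rt) should give methyl (2E,4S,5S)-2,5,9-trimethyl-4-[3-(pivaloyloxy)propyl]-5-[3-(4,4,5,5-tetramethyl-1,3,2-dioxaborolan-2-yl)propanoyl]-3-(tosyloxy)deca-2,8-dienoate F1. Intramolecular Suzuki–Miyaura coupling of this boron homoenolate with the enol tosylate (Pd(OAc)2, RuPhos, K2CO3, toluene–H2O, 80 °C) should then close the same C1–C6 bond with retention of alkene geometry and deliver 14.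

Step 9. The methyl nucleophile may attack from the wrong face, since the axial chain on C3 screens the equatorial trajectory while the axial chain on C2 screens the axial one, and enolisation of the hindered ketone may compete. The fallback sets out from 14 and comes back at 20. Corey–Chaykovsky reaction with dimethylsulfoxonium methylide (Me3S(O)I, NaH, DMSO) adds reversibly and should place the new C–C bond equatorial, giving the spiro-epoxide F2 (oxirane oxygen axial, cis to the C2 chain). LiAlH4 (THF, 0 °C) opens the oxirane at its CH2 and reduces both esters to give (2Z)-2-[(2R,3S,4S)-4-hydroxy-2-(3-hydroxypropyl)-3,4-dimethyl-3-(4-methylpent-3-en-1-yl)cyclohexylidene]propan-1-ol F3. Cross-metathesis with methacrolein as in step 10 gives the enal triol F4, and olefination with 18 as in step 12 (additional base for the free hydroxyls) gives 20.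

Step 10. Metathesis of the trisubstituted prenyl alkene may be slow or stall through catalyst decomposition. The fallback sets out from 15 and comes back at 16. Allylic oxidation of the (E)-methyl group (SeO2 cat., t-BuOOH, CH2Cl2, rt) should give methyl (2Z)-2-[(2R,3S,4S)-4-hydroxy-3-[(3E)-5-hydroxy-4-methylpent-3-en-1-yl]-3,4-dimethyl-2-[3-(pivaloyloxy)propyl]cyclohexylidene]propanoate F5, and MnO2 (CH2Cl2, rt) oxidises this allylic alcohol to 16.

Further compounds

F1 | step 8 | methyl (2E,4S,5S)-2,5,9-trimethyl-4-[3-(pivaloyloxy)propyl]-5-[3-(4,4,5,5-tetramethyl-1,3,2-dioxaborolan-2-yl)propanoyl]-3-(tosyloxy)deca-2,8-dienoate | CC(C)=CCC[C@@](C(=O)CCB1OC(C)(C)C(C)(C)O1)(C)[C@H](CCCOC(=O)C(C)(C)C)/C(=C(/C)C(=O)OC)OS(=O)(=O)c1ccc(C)cc1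
F2 | step 9 | spiro-epoxide of 14 at C4 (oxirane oxygen axial and cis to the C2 chain, CH2 equatorial) | CC(C)=CCC[C@@]1(C)[C@H](CCCOC(=O)C(C)(C)C)/C(=C(/C)C(=O)OC)CC[C@@]12CO2
F3 | step 9 | (2Z)-2-[(2R,3S,4S)-4-hydroxy-2-(3-hydroxypropyl)-3,4-dimethyl-3-(4-methylpent-3-en-1-yl)cyclohexylidene]propan-1-ol | CC(C)=CCC[C@@]1(C)[C@H](CCCO)/C(=C(/C)CO)CC[C@]1(C)O
F4 | step 9 | (2Z)-2-[(2R,3S,4S)-4-hydroxy-2-(3-hydroxypropyl)-3,4-dimethyl-3-[(3E)-4-methyl-5-oxopent-3-en-1-yl]cyclohexylidene]propan-1-ol | O=C/C(C)=C/CC[C@@]1(C)[C@H](CCCO)/C(=C(/C)CO)CC[C@]1(C)O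
F5 | step 10 | methyl (2Z)-2-[(2R,3S,4S)-4-hydroxy-3-[(3E)-5-hydroxy-4-methylpent-3-en-1-yl]-3,4-dimethyl-2-[3-(pivaloyloxy)propyl]cyclohexylidene]propanoate | OC/C(C)=C/CC[C@@]1(C)[C@H](CCCOC(=O)C(C)(C)C)/C(=C(/C)C(=O)OC)CC[C@]1(C)O
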